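## The problem

Broussoflavonol F (29) is a flavonol. A phloroglucinol ring A is fused through C4a and C8a to a 3-hydroxy-4-pyranone ring C, which carries the 4'-hydroxyphenyl ring B at C2. One prenyl (3-methylbut-2-enyl) group sits at C8 of ring A and a second at C3' of ring B. The target has no stereocenter, so nothing has to be controlled in space; the stereocenters that appear on the way (in 8, 10, 12 and 22) are racemic and are erased. The real selectivity problem is positional: C8 and C6 become different only through which ortho oxygen, O1 or O5, closes ring C, and a free 3-prenylphloroacyl unit gives both the 8- and the 6-prenyl series. The two trisubstituted alkenes rule out strong protic or Lewis acids (chroman formation with the neighbouring hydroxyl), electrophilic oxidants such as peracids, dioxiranes and halonium sources, and hydrogenation. The free tetrahydroxyflavonol is also oxidized by air in strong base. The feature that opens the route is ring A itself: oxygens at C5, C7 and C8a in a 1,3,5 relationship, with the prenyl-bearing C8 between the O7 and O1 carbons. A 4-substituted 3-oxycyclobutenone (a masked vinylketene supplying C8a, C8, C7 and C6) and an oxygenated alkyne (C4a and C5) deliver exactly this pattern, and the ketone carbon emerges as the only free hydroxyl, O1.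

## Retrosynthesis

**29 from 28.** The last cut is at the three aryl O–Si bonds, which leads to the 5,7,4'-tris(triisopropylsilyl) ether 28. Silyl ethers are preferred to acetal or benzyl groups because the ring A construction delivers them directly and buffered fluoride removes them. Acetal cleavage would need protic acid beside two prenyl groups with ortho hydroxyls, and hydrogenolysis would saturate the alkenes. The forward step only has to break Si–O bonds without a base strong enough to expose the flavonol to air oxidation.

**28 from 25.** The C3–O bond is cut next, giving flavone 25. Bringing this oxygen in by alkaline peroxide cyclization of a chalcone is set aside: aqueous alkali cleaves aryl silyl ethers ortho and para to a carbonyl, and once O5 is free either ortho oxygen can close ring C. Epoxidation of the flavone double bond is excluded by the prenyl groups. What remains is to make C3 the nucleophile: deprotonation at C3, boration, and oxidation of the C–B bond with a nucleophilic peroxide that isolated trisubstituted alkenes tolerate.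

**25 from 15 and 20.** Ring C is opened at O1–C2 and then at C3–C4. Flavone 25 comes from ynone 23, this from carbinol 22, and 22 from salicylaldehyde 15 and arylacetylene 20. The ynone is already at the oxidation level of the flavone, and the cut divides the molecule into ring A and ring B halves of similar size. Unlike an aldol union, the acetylide addition needs no hydroxide. The forward sequence must close the six-membered ring and not the five-membered aurone, and must do so while O5 is still silylated. A secondary amine, which converts the ynone into enaminone 24 before O1 attacks, meets both demands.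

**20 from 16 and 17.** The ethynyl carbon is removed (alkyne 20 from aldehyde 19), then the silyl group (19 from phenol 18), then the C3'–prenyl bond (18 from 4-hydroxybenzaldehyde 16 and prenyl bromide 17). Direct ortho C-alkylation of the phenoxide is chosen over an O-prenylation and rearrangement sequence because it is one step and cannot give the reverse-prenyl isomer. The price is a separable O-alkylated by-product at the cheapest point of the synthesis.

**15 from 13.** The C4a–C4 bond is cut, leading to phenol 13. In 13 the only free position ortho to the hydroxyl is the future C4a, so a chelation-controlled ortho-formylation has one site to choose. The other open ring carbon lies between two bulky silyloxy groups and is para to the hydroxyl.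

**13 from 8 and 4.** Ring A is taken apart at C4a–C8a, C5–C6 and C8–C8a, which leads to cyclobutenone 8 and siloxyalkyne 4. The neighbouring options, C-prenylation or Claisen chemistry on a preformed phloroglucinol, leave the O1/O5 question to substrate bias. The annulation builds the ring around the prenyl group and gives a single isomer in which O5 and O7 are silylated and O1 is free. Both precursors are small and acyclic or four-membered. The forward reaction is asked for one regiochemical decision, the orientation of the alkyne on the ketene.

**8 from 5, 1 and 2.** Cyclobutenone 8 is cut at its two ring bonds into prenylketene 7 and a second molecule of alkyne 4. The ketene comes from acid chloride 6 and this from 5-methylhex-4-enoic acid 5. Alkyne 4 is cut at O–Si and C–O into lithium ethynolate 3, which comes from the lithium acetylide complex 1 and an oxygen donor, and triisopropylsilyl chloride 2. One alkyne thus serves twice and supplies both O5 and O7.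

## Roads not taken

Alternative 1: The two prenyl alkenes are cut, leading to the 8,3'-diallyl flavonol tetrakis(methoxymethyl) ether A2 and 2-methylbut-2-ene A3. In the forward direction a second-generation ruthenium alkylidene metathesis catalyst exchanges both terminal alkenes and gives tetrakis-O-(methoxymethyl) broussoflavonol F, A1.
- Merits: the sensitive trisubstituted alkenes appear only at the end, allyl groups are placed by reliable aromatic rearrangements, and the flavonol core can be made by classical alkaline peroxide chemistry. In flavonol formation this road is better precedented than step 11 of the chosen plan, and it is probably not longer.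
- Weak points: placing the allyl group at C8 and not C6 still depends on the bias of a rearrangement on ring A. Two cross-metatheses must both go to completion on one substrate with a chelating 3-alkoxy-4-ketone. Unmasking A1 needs acid on four acetals beside two prenyl groups with ortho oxygens.
- Against this the chosen plan sets a C8 placement fixed by construction and an acid-free final step.

Alternative 2: Ring C is cut at C3–C4 and O1–C2, leading to the prenylated salicylaldehyde A5 and the ring B sulfoxonium ylide A6. A cationic trivalent rhodium catalyst of the pentamethylcyclopentadienyl type would activate the formyl C–H bond, insert the carbene carbon and, after condensation, give 5,7,4'-tris(methoxymethoxy)-8,3'-diprenylflavone, A4.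
- Merits: one catalytic operation joins the halves and closes ring C. Steps 9 and 10 of the chosen plan need two operations and pass through a labile carbinol, so this road is one step shorter and more convergent at this point.
- Weak points: A4 is a flavone, so the C3 oxygen must still be added as in step 11. An electrophilic high-valent metal must leave two trisubstituted alkenes with allylic C–H bonds alone. A5 has the same O1/O5 differentiation problem, which the annulation does not solve. The acetals again leave with acid.
- The chosen plan answers with stoichiometric main-group chemistry whose tolerance of prenyl and silyl groups is predictable, and with a ring A synthesis that solves the regiochemistry. Its aldehyde 15 is the silyl counterpart of A5, so this annulation could be tried from 15 if steps 9 and 10 disappoint.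

Alternative 3: Both benzylic-to-vinylic bonds of the prenyl chains are cut, leading to the 8,3'-bis(bromomethyl) flavonol tetraacetate A8 and the 2-methylprop-1-enylboronate A9. Zerovalent palladium with a phosphine ligand would couple twice to give broussoflavonol F tetraacetate, A7.
- Merits: the alkenes are made last, and the acetates leave under mild base, a final step as gentle to the prenyl groups as the fluoride step of the chosen plan.
- Weak points: A8 requires an 8,3'-dimethyl flavonol, so the C8/C6 question returns at the methyl stage. It also needs a double benzylic bromination that must spare C6–H of an oxygenated ring. Benzylic bromides flanked by acetoxy groups meet the aqueous base of the coupling, where acetate loss opens quinone methide pathways.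
- The chosen plan needs no functional-group interconversion on the side chains and carries the finished prenyl groups through conditions chosen for them.

Key step: step 4

Assumption: the oxidation of lithium acetylides to ynolates by lithium tert-butyl peroxide is taken to extend to the parent acetylide, used as its commercial ethylenediamine complex 1; acid 5 is taken as a catalogue compound.

Step 1
Reactants: 1 lithium acetylide–ethylenediamine complex; 2 triisopropylsilyl chloride
Product: 4 (triisopropylsilyloxy)acetylene, via lithium ethynolate 3 (not isolated)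
Conditions: t-BuOOH, LiN(SiMe3)2, THF, −78 °C; 1, −78 to 0 °C; then 2, −78 °C to rt
Reagents that add atoms: tert-butyl hydroperoxide, CC(C)(C)OO
Why: Lithium tert-butyl peroxide is an electrophilic oxygen (oxenoid) donor toward lithium acetylides and should give the ynolate with loss of tert-butoxide; the bulky silyl chloride then silylates the ynolate at oxygen and not at carbon (acetylide oxidation followed by O-silylation of an ynolate).

Step 2
Reactants: 5 5-methylhex-4-enoic acid
Product: 6 5-methylhex-4-enoyl chloride
Conditions: (COCl)2, DMF (cat.), CH2Cl2, 0 °C to rt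
Reagents that add atoms: oxalyl chloride, O=C(Cl)C(=O)Cl
Why: Vilsmeier-type activation converts the acid into the acid chloride with only gaseous by-products; low temperature and removal of HCl in the gas stream should keep the trisubstituted alkene from hydrochlorination.

Step 3
Reactants: 6 5-methylhex-4-enoyl chloride; 4 (triisopropylsilyloxy)acetylene
Product: 8 4-(3-methylbut-2-enyl)-3-(triisopropylsilyloxy)cyclobut-2-en-1-one (racemic), via prenylketene 7 (not isolated)
Conditions: Et3N, CH2Cl2, slow addition of 6, 0 °C to rt
Reagents that add atoms: none
Why: Dehydrochlorination gives aldoketene 7, which is trapped as it forms by the electron-rich ynol ether in a [2+2] cycloaddition; the nucleophilic CH carbon of the alkyne attacks the ketene carbonyl carbon, so the silyloxy group ends at C3 and the prenyl group at C4 (ketene–ynol ether cycloaddition), and the C4 stereocenter is racemic and is lost in step 4.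

Step 4
Reactants: 8 4-(3-methylbut-2-enyl)-3-(triisopropylsilyloxy)cyclobut-2-en-1-one; 4 (triisopropylsilyloxy)acetylene
Product: 13 2-(3-methylbut-2-enyl)-3,5-bis(triisopropylsilyloxy)phenol, via vinylketene 9 (not isolated), via vinylcyclobutenone 10 (not isolated), via dienylketene 11 (not isolated), via cyclohexadienone 12 (not isolated)
Conditions: 4 (1.5 equiv), toluene, 80 °C then 110 °C, sealed vessel, argon
Reagents that add atoms: none
Why: Heating opens cyclobutenone 8 by four-electron conrotatory electrocyclic ring opening to the 3-silyloxy vinylketene 9, the prenyl-bearing carbon turning outward. The ketene C=C bond of 9 adds alkyne 4 in a regioselective [2+2] cycloaddition to the 4-vinylcyclobutenone 10, which opens again to dienylketene 11; six-electron electrocyclization of 11 gives cyclohexadienone 12 (bond C8a–C8), and enolization gives phenol 13. This is the Danheiser benzannulation, and the closest known reaction type is the resorcinol synthesis from cyclobutenones and triisopropylsilyloxyalkynes. The one ring formed, ring A, closes by disrotatory 6π electrocyclization of the dienylketene; both cyclobutenone openings are reversible, so the isomer of 11 able to cyclize is drained through the irreversible aromatization. No stereocenter remains: those of 8, 10 and 12 are racemic and are erased by tautomerization. The selectivity needed is the orientation of the ketene–alkyne addition, and the polarity of the partners secures it: the unsubstituted carbon of the ynol ether is the nucleophilic terminus and bonds to the ketene carbonyl carbon (C4a to C8a), which places the alkyne oxygen at C5 and leaves the former ketone oxygen as the only free hydroxyl, O1, next to the prenyl group. The bulky silyl groups slow the oxygen-to-carbon silyl shift of the alkyne and silyl transfer to the new phenol, and the excess of 4 keeps free vinylketene scarce so that the phenol is not acylated by it.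

Step 5
Reactants: 13 2-(3-methylbut-2-enyl)-3,5-bis(triisopropylsilyloxy)phenol
Product: 15 2-hydroxy-3-(3-methylbut-2-enyl)-4,6-bis(triisopropylsilyloxy)benzaldehyde, via salicyl alcohol 14 (not isolated)
Conditions: MgCl2, Et3N, (CH2O)n, MeCN, reflux
Reagents that add atoms: paraformaldehyde (as formaldehyde), C=O
Why: Magnesium-mediated ortho-formylation (Casnati–Skattebøl): the magnesium phenoxide delivers coordinated formaldehyde through a six-membered transition state to the only free ortho carbon (future C4a), and salicyl alcohol 14 is oxidized in the flask by hydride transfer to a second formaldehyde; the amine/MgCl2 medium should leave the aryl silyl ethers and the prenyl alkene untouched.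

Step 6
Reactants: 16 4-hydroxybenzaldehyde; 17 prenyl bromide (1-bromo-3-methylbut-2-ene)
Product: 18 4-hydroxy-3-(3-methylbut-2-enyl)benzaldehyde
Conditions: KOH, H2O, rt
Reagents that add atoms: none
Why: C-Alkylation of a phenoxide in water, where hydrogen bonding to the oxygen disfavours O-alkylation; the para position is blocked by the formyl group, so the prenyl group enters ortho to the hydroxyl, and the O-prenyl ether is the expected separable by-product.

Step 7
Reactants: 18 4-hydroxy-3-(3-methylbut-2-enyl)benzaldehyde; 2 triisopropylsilyl chloride
Product: 19 3-(3-methylbut-2-enyl)-4-(triisopropylsilyloxy)benzaldehyde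
Conditions: imidazole, DMAP (cat.), DMF, rt
Reagents that add atoms: none
Why: Standard imidazole-promoted O-silylation of a phenol; the silyl group matches those of ring A so that one fluoride step frees all hydroxyls at the end.

Step 8
Reactants: 19 3-(3-methylbut-2-enyl)-4-(triisopropylsilyloxy)benzaldehyde
Product: 20 4-ethynyl-2-(3-methylbut-2-enyl)-1-(triisopropylsilyloxy)benzene
Conditions: Me3SiCHN2, n-BuLi, THF, −78 °C to rt
Reagents that add atoms: (trimethylsilyl)diazomethane, C[Si](C)(C)C=[N+]=[N-]
Why: Colvin rearrangement: lithiated (trimethylsilyl)diazomethane adds to the aldehyde, Peterson elimination and loss of N2 give an alkylidene carbene, and a 1,2-shift gives the terminal alkyne; the medium is free of alkoxide and fluoride, so the aryl silyl ether para to the reacting carbon should survive.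

Step 9
Reactants: 20 4-ethynyl-2-(3-methylbut-2-enyl)-1-(triisopropylsilyloxy)benzene; 15 2-hydroxy-3-(3-methylbut-2-enyl)-4,6-bis(triisopropylsilyloxy)benzaldehyde
Product: 22 1-[2-hydroxy-3-(3-methylbut-2-enyl)-4,6-bis(triisopropylsilyloxy)phenyl]-3-[3-(3-methylbut-2-enyl)-4-(triisopropylsilyloxy)phenyl]prop-2-yn-1-ol (racemic), via lithium acetylide 21 (not isolated)
Conditions: 20 (2.3 equiv), n-BuLi, THF, −78 °C; then 15, −78 to 0 °C; pH 7 buffer work-up
Reagents that add atoms: none
Why: Addition of a lithium acetylide to a salicylaldehyde: the first equivalent deprotonates the phenol and the second adds to the formyl group, forming C3–C4; the carbinol stereocenter is racemic and disappears in step 10, excess 20 is recovered, and the neutral work-up guards the electron-rich benzylic carbinol against ionization.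

Step 10
Reactants: 22 1-[2-hydroxy-3-(3-methylbut-2-enyl)-4,6-bis(triisopropylsilyloxy)phenyl]-3-[3-(3-methylbut-2-enyl)-4-(triisopropylsilyloxy)phenyl]prop-2-yn-1-ol
Product: 25 8-(3-methylbut-2-enyl)-2-[3-(3-methylbut-2-enyl)-4-(triisopropylsilyloxy)phenyl]-5,7-bis(triisopropylsilyloxy)-4H-chromen-4-one, via ynone 23 (not isolated), via enaminone 24 (not isolated)
Conditions: MnO2, CH2Cl2, rt; filter; then Et2NH, EtOH–THF, rt
Reagents that add atoms: none
Why: Activated MnO2 oxidizes the benzylic and propargylic alcohol to the ynone without touching the prenyl groups; the secondary amine adds in conjugate fashion to give enaminone 24, and the O1 hydroxyl displaces the amine at the β-carbon by addition–elimination, a closure that can only give the six-membered ring C and not the aurone. O5 is still silylated under these mild conditions, so only O1 can close the ring and the prenyl group is fixed at C8.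

Step 11
Reactants: 25 8-(3-methylbut-2-enyl)-2-[3-(3-methylbut-2-enyl)-4-(triisopropylsilyloxy)phenyl]-5,7-bis(triisopropylsilyloxy)-4H-chromen-4-one
Product: 28 3-hydroxy-8-(3-methylbut-2-enyl)-2-[3-(3-methylbut-2-enyl)-4-(triisopropylsilyloxy)phenyl]-5,7-bis(triisopropylsilyloxy)-4H-chromen-4-one, via 3-lithioflavone 26 (not isolated), via boronate 27 (not isolated)
Conditions: LiN(i-Pr)2, THF, −78 °C; B(OMe)3, −78 to 0 °C; then AcOH, 30% H2O2, 0 °C
Reagents that add atoms: hydrogen peroxide, OO
Why: Flavones are deprotonated at C3 (vinylic, α to the carbonyl) by lithium amides at −78 °C; boration and oxidation of the C–B bond give the 3-hydroxyl (lithiation–boration–oxidation), and weakly acidic H2O2 at 0 °C is too poor an electrophile to epoxidize the isolated trisubstituted alkenes.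

Step 12
Reactants: 28 3-hydroxy-8-(3-methylbut-2-enyl)-2-[3-(3-methylbut-2-enyl)-4-(triisopropylsilyloxy)phenyl]-5,7-bis(triisopropylsilyloxy)-4H-chromen-4-one
Product: 29 broussoflavonol F
Conditions: Bu4NF, AcOH, THF, 0 °C to rt, argon
Reagents that add atoms: none
Why: Fluoride cleaves the three aryl silyl ethers through Si–F bond formation; acetic acid buffering keeps the liberated flavonol out of the strongly basic regime in which it is air-oxidized, and no acid able to cyclize the prenyl groups onto the ortho hydroxyls is present.

**Compound list**

1 | lithium acetylide–ethylenediamine complex | [Li+].[C-]#C.NCCN | starting material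
2 | triisopropylsilyl chloride | CC(C)[Si](Cl)(C(C)C)C(C)C | starting material
3 | lithium ethynolate | [Li+].[O-]C#C | intermediate
4 | (triisopropylsilyloxy)acetylene | C#CO[Si](C(C)C)(C(C)C)C(C)C | intermediate
5 | 5-methylhex-4-enoic acid | CC(C)=CCCC(=O)O | starting material
6 | 5-methylhex-4-enoyl chloride | CC(C)=CCCC(=O)Cl | intermediate
7 | prenylketene (5-methylhexa-1,4-dien-1-one) | CC(C)=CCC=C=O | intermediate
8 | 4-(3-methylbut-2-enyl)-3-(triisopropylsilyloxy)cyclobut-2-en-1-one, racemic | CC(C)=CCC1C(=O)C=C1O[Si](C(C)C)(C(C)C)C(C)C | intermediate
9 | (3Z)-7-methyl-3-(triisopropylsilyloxy)octa-1,3,6-trien-1-one | O=C=C/C(O[Si](C(C)C)(C(C)C)C(C)C)=C/CC=C(C)C | intermediate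
10 | 4-[(1Z)-5-methyl-1-(triisopropylsilyloxy)hexa-1,4-dienyl]-3-(triisopropylsilyloxy)cyclobut-2-en-1-one, racemic | O=C1C=C(O[Si](C(C)C)(C(C)C)C(C)C)C1/C(O[Si](C(C)C)(C(C)C)C(C)C)=C/CC=C(C)C | intermediate
11 | (3E,5Z)-9-methyl-3,5-bis(triisopropylsilyloxy)deca-1,3,5,8-tetraen-1-one | O=C=C/C(O[Si](C(C)C)(C(C)C)C(C)C)=C\C(O[Si](C(C)C)(C(C)C)C(C)C)=C\CC=C(C)C | intermediate
12 | 6-(3-methylbut-2-enyl)-3,5-bis(triisopropylsilyloxy)cyclohexa-2,4-dien-1-one, racemic | CC(C)=CCC1C(=O)C=C(O[Si](C(C)C)(C(C)C)C(C)C)C=C1O[Si](C(C)C)(C(C)C)C(C)C | intermediate
13 | 2-(3-methylbut-2-enyl)-3,5-bis(triisopropylsilyloxy)phenol | CC(C)=CCc1c(O)cc(O[Si](C(C)C)(C(C)C)C(C)C)cc1O[Si](C(C)C)(C(C)C)C(C)C | intermediate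
14 | 2-(hydroxymethyl)-6-(3-methylbut-2-enyl)-3,5-bis(triisopropylsilyloxy)phenol | OCc1c(O)c(CC=C(C)C)c(O[Si](C(C)C)(C(C)C)C(C)C)cc1O[Si](C(C)C)(C(C)C)C(C)C | intermediate
15 | 2-hydroxy-3-(3-methylbut-2-enyl)-4,6-bis(triisopropylsilyloxy)benzaldehyde | O=Cc1c(O)c(CC=C(C)C)c(O[Si](C(C)C)(C(C)C)C(C)C)cc1O[Si](C(C)C)(C(C)C)C(C)C | intermediate
16 | 4-hydroxybenzaldehyde | O=Cc1ccc(O)cc1 | starting material
17 | prenyl bromide (1-bromo-3-methylbut-2-ene) | CC(C)=CCBr | starting material
18 | 4-hydroxy-3-(3-methylbut-2-enyl)benzaldehyde | CC(C)=CCc1cc(C=O)ccc1O | intermediate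
19 | 3-(3-methylbut-2-enyl)-4-(triisopropylsilyloxy)benzaldehyde | CC(C)=CCc1cc(C=O)ccc1O[Si](C(C)C)(C(C)C)C(C)C | intermediate
20 | 4-ethynyl-2-(3-methylbut-2-enyl)-1-(triisopropylsilyloxy)benzene | C#Cc1ccc(O[Si](C(C)C)(C(C)C)C(C)C)c(CC=C(C)C)c1 | intermediate
21 | lithium acetylide of 20 | [Li]C#Cc1ccc(O[Si](C(C)C)(C(C)C)C(C)C)c(CC=C(C)C)c1 | intermediate
22 | 1-[2-hydroxy-3-(3-methylbut-2-enyl)-4,6-bis(triisopropylsilyloxy)phenyl]-3-[3-(3-methylbut-2-enyl)-4-(triisopropylsilyloxy)phenyl]prop-2-yn-1-ol, racemic | OC(C#Cc1ccc(O[Si](C(C)C)(C(C)C)C(C)C)c(CC=C(C)C)c1)c1c(O)c(CC=C(C)C)c(O[Si](C(C)C)(C(C)C)C(C)C)cc1O[Si](C(C)C)(C(C)C)C(C)C | intermediate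
23 | 1-[2-hydroxy-3-(3-methylbut-2-enyl)-4,6-bis(triisopropylsilyloxy)phenyl]-3-[3-(3-methylbut-2-enyl)-4-(triisopropylsilyloxy)phenyl]prop-2-yn-1-one | O=C(C#Cc1ccc(O[Si](C(C)C)(C(C)C)C(C)C)c(CC=C(C)C)c1)c1c(O)c(CC=C(C)C)c(O[Si](C(C)C)(C(C)C)C(C)C)cc1O[Si](C(C)C)(C(C)C)C(C)C | intermediate
24 | (E)-3-(diethylamino)-1-[2-hydroxy-3-(3-methylbut-2-enyl)-4,6-bis(triisopropylsilyloxy)phenyl]-3-[3-(3-methylbut-2-enyl)-4-(triisopropylsilyloxy)phenyl]prop-2-en-1-one (drawn as the E isomer) | O=C(/C=C(/N(CC)CC)c1ccc(O[Si](C(C)C)(C(C)C)C(C)C)c(CC=C(C)C)c1)c1c(O)c(CC=C(C)C)c(O[Si](C(C)C)(C(C)C)C(C)C)cc1O[Si](C(C)C)(C(C)C)C(C)C | intermediate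
25 | 8-(3-methylbut-2-enyl)-2-[3-(3-methylbut-2-enyl)-4-(triisopropylsilyloxy)phenyl]-5,7-bis(triisopropylsilyloxy)-4H-chromen-4-one | CC(C)=CCc1cc(-c2cc(=O)c3c(O[Si](C(C)C)(C(C)C)C(C)C)cc(O[Si](C(C)C)(C(C)C)C(C)C)c(CC=C(C)C)c3o2)ccc1O[Si](C(C)C)(C(C)C)C(C)C | intermediate
26 | 3-lithio derivative of flavone 25 | CC(C)=CCc1cc(-c2oc3c(CC=C(C)C)c(O[Si](C(C)C)(C(C)C)C(C)C)cc(O[Si](C(C)C)(C(C)C)C(C)C)c3c(=O)c2[Li])ccc1O[Si](C(C)C)(C(C)C)C(C)C | intermediate
27 | dimethyl boronate at C3 of flavone 25 | CC(C)=CCc1cc(-c2oc3c(CC=C(C)C)c(O[Si](C(C)C)(C(C)C)C(C)C)cc(O[Si](C(C)C)(C(C)C)C(C)C)c3c(=O)c2B(OC)OC)ccc1O[Si](C(C)C)(C(C)C)C(C)C | intermediate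
28 | 3-hydroxy-8-(3-methylbut-2-enyl)-2-[3-(3-methylbut-2-enyl)-4-(triisopropylsilyloxy)phenyl]-5,7-bis(triisopropylsilyloxy)-4H-chromen-4-one | CC(C)=CCc1cc(-c2oc3c(CC=C(C)C)c(O[Si](C(C)C)(C(C)C)C(C)C)cc(O[Si](C(C)C)(C(C)C)C(C)C)c3c(=O)c2O)ccc1O[Si](C(C)C)(C(C)C)C(C)C | intermediate
29 | broussoflavonol F, 3,5,7-trihydroxy-2-[4-hydroxy-3-(3-methylbut-2-enyl)phenyl]-8-(3-methylbut-2-enyl)-4H-chromen-4-one | CC(C)=CCc1cc(-c2oc3c(CC=C(C)C)c(O)cc(O)c3c(=O)c2O)ccc1O | target

**Step count and risks**

Total: 12 steps. Longest linear sequence: 8 steps (step 1 or 2, then 3, 4, 5, 9, 10, 11, 12). The ring B branch (steps 6 to 8) joins at step 9.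

Least certain steps:

- **Step 4 (key step).** Several processes could erode the annulation. Silicon may shift from oxygen to carbon in alkyne 4 at the reaction temperature. The new phenol may be acylated by the vinylketene. A silyl group may be lost from the vinylogous silyl ester before ring opening. The donor-substituted vinylketene may dimerize if the cycloaddition is slow.
  - Fallback: set out from triisopropylsilyl chloride 2 and prenyl bromide 17. Phloroglucinol F1 is silylated twice with 2 and imidazole to 3,5-bis(triisopropylsilyloxy)phenol F2. Its sodium phenoxide (NaH, toluene) is C-prenylated with 17 at one of the two equivalent ortho carbons, which gives 13 and returns to the route there. This pays with statistical silylation and competing O-alkylation.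

- **Step 1.** The monolithium acetylide may disproportionate on warming, the peroxide may attack the diamine, and the volatile, acid-sensitive product may be lost on isolation.
  - Fallback: set out from 2. The ynolate is generated by a Kowalski-type carbenoid rearrangement instead: ethyl formate with LiCHBr2, then LiN(SiMe3)2 and n-BuLi, with hydrogen migration in the bromo enolate dianion. Silylation with 2 returns to the route at 4.

- **Step 9.** Addition to the deactivated, hindered lithium phenoxide aldehyde may be slow, and the electron-rich carbinol may ionize toward an ortho-quinone methide during work-up.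
  - Fallback: reverse the polarity. Acetylide 21 (from 20) is formylated with DMF to 3-[3-(3-methylbut-2-enyl)-4-(triisopropylsilyloxy)phenyl]prop-2-ynal F3. The bromomagnesium phenoxide of 13 (EtMgBr, toluene) is hydroxyalkylated by F3 at its ortho carbon. This sets out from 13 and 20, bypasses step 5, and returns at 22.

- **Step 11.** The 3-lithio flavone may undergo ring opening by β-elimination of the O1 phenoxide, boration may be incomplete, and the flavonol may suffer oxidative damage by peroxide.
  - Fallback: set out from 25. Conjugate reduction with LiBH(s-Bu)3 at −78 °C gives the flavanone enolate, which is hydroxylated with 2-(phenylsulfonyl)-3-phenyloxaziridine to the trans-3-hydroxyflavanone F4 (racemic). Oxidation of its secondary alcohol with Dess–Martin periodinane gives the 3,4-dione, whose enol is 28, where the route is rejoined.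

**Further compounds**

F1 | step 4 | phloroglucinol (benzene-1,3,5-triol) | Oc1cc(O)cc(O)c1
F2 | step 4 | 3,5-bis(triisopropylsilyloxy)phenol | Oc1cc(O[Si](C(C)C)(C(C)C)C(C)C)cc(O[Si](C(C)C)(C(C)C)C(C)C)c1
F0 | step 1 | none | none
F3 | step 9 | 3-[3-(3-methylbut-2-enyl)-4-(triisopropylsilyloxy)phenyl]prop-2-ynal | O=CC#Cc1ccc(O[Si](C(C)C)(C(C)C)C(C)C)c(CC=C(C)C)c1
F4 | step 11 | trans-3-hydroxy-8-(3-methylbut-2-enyl)-2-[3-(3-methylbut-2-enyl)-4-(triisopropylsilyloxy)phenyl]-5,7-bis(triisopropylsilyloxy)chroman-4-one, racemic, one enantiomer drawn | O=C1[C@@H](O)[C@H](c2ccc(O[Si](C(C)C)(C(C)C)C(C)C)c(CC=C(C)C)c2)Oc2c(CC=C(C)C)c(O[Si](C(C)C)(C(C)C)C(C)C)cc(O[Si](C(C)C)(C(C)C)C(C)C)c12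
A1 | alternative 1 | 3,5,7,4'-tetrakis-O-(methoxymethyl) broussoflavonol F | CC(C)=CCc1cc(-c2oc3c(CC=C(C)C)c(OCOC)cc(OCOC)c3c(=O)c2OCOC)ccc1OCOC
A2 | alternative 1 | 8,3'-diallyl-3,5,7,4'-tetrakis(methoxymethoxy)flavone | C=CCc1cc(-c2oc3c(CC=C)c(OCOC)cc(OCOC)c3c(=O)c2OCOC)ccc1OCOC
A3 | alternative 1 | 2-methylbut-2-ene | CC=C(C)C
A4 | alternative 2 | 5,7,4'-tris(methoxymethoxy)-8,3'-diprenylflavone | CC(C)=CCc1cc(-c2cc(=O)c3c(OCOC)cc(OCOC)c(CC=C(C)C)c3o2)ccc1OCOC
A5 | alternative 2 | 2-hydroxy-4,6-bis(methoxymethoxy)-3-(3-methylbut-2-enyl)benzaldehyde | O=Cc1c(O)c(CC=C(C)C)c(OCOC)cc1OCOC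
A6 | alternative 2 | dimethylsulfoxonium 2-[4-(methoxymethoxy)-3-(3-methylbut-2-enyl)phenyl]-2-oxoethylide | CS(C)(=O)=CC(=O)c1ccc(OCOC)c(CC=C(C)C)c1
A7 | alternative 3 | broussoflavonol F tetraacetate | CC(C)=CCc1cc(-c2oc3c(CC=C(C)C)c(OC(C)=O)cc(OC(C)=O)c3c(=O)c2OC(C)=O)ccc1OC(C)=O
A8 | alternative 3 | 8,3'-bis(bromomethyl)-3,5,7,4'-tetraacetoxyflavone | BrCc1cc(-c2oc3c(CBr)c(OC(C)=O)cc(OC(C)=O)c3c(=O)c2OC(C)=O)ccc1OC(C)=O
A9 | alternative 3 | 2-methylprop-1-enylboronic acid pinacol ester | CC(C)=CB1OC(C)(C)C(C)(C)O1
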